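The rate constants are those of an exercise; the flask was simulated.

The vessel is a stirred, isothermal flask of constant volume, and the flasks differ in how the charge goes in.

in all of them: protic impurity 0.300 mM; time 1.5 min

| flask | first end groups | second end groups | remark |
|---|---|---|---|
| winter | 1.0 mM (fed, over 80 s) | 0.900 mM | all else is in the flask from the start; the feed brings no volume worth counting |
| dusk | 1.0 mM | 0.900 mM (fed, over 80 s) | all else is in the flask from the start; the feed brings no volume worth counting |
| summer | 1.0 mM (in portions, 5, over 80 s) | 0.900 mM | first portion at the start, last at 80 s |
| spring | 1.0 mM | 0.900 mM | everything together at the start |
| dawn | 1.0 mM | 0.900 mM (fed, over 20 s) | all else is in the flask from the start; the feed brings no volume worth counting |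

    second end groups + protic impurity → quenched reagent (k1 = 56.7 L mol⁻¹ s⁻¹)
    first end groups + second end groups → links + by-product (k2 = 93.7 L mol⁻¹ s⁻¹)
    links ⇌ isomer of the product (K3 = 25, k3 = 0.0262 s⁻¹)
    2 second end groups → homo dimer (k4 = 8.68 L mol⁻¹ s⁻¹)

- for a step with 2 of a species take k times the square, and two of it per event
- run time (winter): 1.5 min

- the flask that comes out highest in amount of links, in percent of the first end groups charged, or "all alike" when all lie within 1.5 percentage points (winter / dusk / summer / spring / dawn / all alike)
- links at the end, in percent of the first end groups charged, winter
- links at the end, in percent of the first end groups charged, dusk
- links at the end, in percent of the first end groups charged, summer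
- links at the end, in percent of the first end groups charged, spring
- links at the end, in percent of the first end groups charged, dawn

We draw the links curve for spring first, then carry its time constant to dusk.

1. Start: in spring, c(links) rises at 0.0843 mM s⁻¹, the coupling rate at the charge.

2. Knee: in spring, second end groups are the limiting reagent, 0.900 mM against 1.0 mM of first end groups. Summing their coupling, quenching and dimerising rates at the charge gives them a lifetime of 7.92 s. Coupling takes 74.2% of that traffic at the charge, so, holding this share, we reckon a burst of about 0.668 mM of links.

3. Drain: links turn into isomer of the product, and a little returns. The two directions together give 36.7 s: this is the memory time of the links, in which their excess over equilibrium falls by a factor e. The lifetime of the burst in spring is shorter than this, so we treat making and draining as two stages.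

4. Crossing: in spring, we reckon that the falling rate of making meets the rising forward loss at about 13.9 s, the top of the curve.

5. Level: in spring, we reckon that equilibrium leaves links a share of the coupled amount, 0.0257 mM, or 2.57% of the charge.

6. End: in spring, 2.24 memory times lie between the knee and the reading, so we expect 0.0942 mM, or 9.42% of the charge.

7. Dusk: the feed outlasts the memory time, so in dusk we reckon links climbing towards a plateau instead of bursting. We take fed second end groups as used on arrival, neglect the dimer and the return from the isomer of the product, and hold the charged concentrations, so coupling takes 84.6% of the feed and the plateau is 0.349 mM. This gives 0.310 mM of links when the feed stops and 0.236 mM at the reading, or 23.6% of the charge, which is more than we reckon for spring.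

The forecast names dusk, with 13% for winter, 24% for dusk, 10.5% for summer, 11.4% for spring and 14.7% for dawn, holding that “slow feeding of the second end groups keeps the coupling running to the end”.

The simulation puts dusk highest: winter 13.9%, dusk 24.6%, summer 13.6%, spring 11.4%, dawn 14.3%. Our reckoning lies 1.9 percentage points below the simulated value for spring and 0.99 points below that for dusk. A neighbour of spring is charged with 0.23 mM of second end groups and keeps the same memory time. The lifetime of its second end groups at the charge is 8.72 s, its reckoned burst 0.188 mM, and 2.21 memory times follow, so we reckon links at 2.70% of the charge. In that neighbour, first end groups end at 81.0% and links at 2.88%.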